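## Retrosynthetic overview

1. Structural feature: in ring A (the 2-formylindole), C3 is bonded to C3a on one side and to the methine carbon on the other. C3 and the methine carbon are therefore treated as the two carbons of an alkyne that already holds one indol-3-yl group. C2 is the propargylic carbon that carries N1 and an ester standing in for the formyl group.
2. Key disconnection: C3–C3a and the bond from the methine carbon to C3 of the second indol-3-yl group are cut together. This leads back to an N-(2-iodophenyl)alkynylglycine ester and an indol-3-ylboronate, and a hydrogen shift from C2 to the methine carbon then aromatises ring A.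
3. The alkynylglycine ester is cut at the C2–alkyne bond into 2-iodoaniline, ethyl glyoxylate and 1-Boc-3-ethynylindole. The last comes from 1-Boc-3-iodoindole and ethynyltrimethylsilane.
4. Ring order: both outer indoles and the benzene half of ring A are purchased, and the pyrrole half of ring A is the only ring formed (step 4). Boc removal, ester reduction and alcohol oxidation finish the route.

Key step: step 4

Remark: the target has no stereocentre. The alkynylglycine ester and the alkylideneindoline each hold one, are carried as racemates, and lose it in the key step. Ethyl glyoxylate is taken as its commercial toluene solution.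

## Route

Step 1
Reactants: 1 tert-butyl 3-iodo-1H-indole-1-carboxylate; 2 ethynyltrimethylsilane
Product: 3 tert-butyl 3-[(trimethylsilyl)ethynyl]-1H-indole-1-carboxylate
Conditions: PdCl2(PPh3)2 (2 mol%), CuI (4 mol%), Et3N, THF, Ar, rt
Reagents that add atoms: none
Why: Sonogashira coupling, in which the C3–I bond of the N-acylated indole adds readily to zerovalent palladium at room temperature and the carbamate is inert to Et3N, whereas carbonate/methanol or organolithium homologation of the 3-carbaldehyde would endanger the indole N-Boc group.

Step 2
Reactants: 3 tert-butyl 3-[(trimethylsilyl)ethynyl]-1H-indole-1-carboxylate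
Product: 4 tert-butyl 3-ethynyl-1H-indole-1-carboxylate
Conditions: TBAF (1.1 equiv), AcOH (1.1 equiv), THF, 0 °C
Reagents that add atoms: none
Why: Fluoride-induced protodesilylation of an alkynylsilane, buffered with AcOH at 0 °C so that the medium stays non-basic and the labile indole N-Boc group survives.

Step 3
Reactants: 4 tert-butyl 3-ethynyl-1H-indole-1-carboxylate; 5 2-iodoaniline; 6 ethyl glyoxylate
Product: 8 ethyl 2-[(2-iodophenyl)amino]-4-[1-(tert-butoxycarbonyl)-1H-indol-3-yl]but-3-ynoate (racemic), via glyoxylate N-(2-iodophenyl)imine 7 (not isolated)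
Conditions: 5, 6 (ca. 50% in PhMe, briefly heated to depolymerise), 4 Å MS, PhMe, rt; then 4, CuBr (10 mol%), Ar, dark, rt
Reagents that add atoms: none
Why: Three-component imine alkynylation (A3-type coupling), in which the copper acetylide from CuBr and 4 adds to the strongly electrophilic C=N bond of the glyoxylate aldimine at room temperature, far below the temperature at which copper would engage the aryl iodide, and the new C2 stereocentre forms racemic, which is harmless because step 4 erases it.

Step 4
Reactants: 8 ethyl 2-[(2-iodophenyl)amino]-4-[1-(tert-butoxycarbonyl)-1H-indol-3-yl]but-3-ynoate; 9 tert-butyl 3-(4,4,5,5-tetramethyl-1,3,2-dioxaborolan-2-yl)-1H-indole-1-carboxylate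
Product: 11 ethyl 3-{bis[1-(tert-butoxycarbonyl)-1H-indol-3-yl]methyl}-1H-indole-2-carboxylate, via 3-(diindolylmethylidene)indoline-2-carboxylate 10 (not isolated)
Conditions: Pd(PPh3)4 (5 mol%), 9 (1.5 equiv), K3PO4 (3 equiv), dioxane–H2O (10:1), degassed, Ar, 80 °C
Reagents that add atoms: none
Why: Zerovalent palladium inserts into the C–I bond of 8, the arylpalladium iodide adds syn across the tethered triple bond to form C3a–C3, and the vinylpalladium, now on the carbon bearing the first indolyl group, transmetalates with 9 and reductively eliminates to form the second methine–indole bond, giving 10. K3PO4 then removes the C2 hydrogen of 10, which is activated by the ester, the nitrogen and the allylic position, and reprotonation of the delocalised anion at the exocyclic carbon (net 1,3-hydrogen shift) gives 11, driven by the aromaticity gained in ring A. The closest known reaction type is the domino Heck carbopalladation/Suzuki–Miyaura termination of 2-haloaryl-tethered alkynes, which gives 3-(diarylmethylidene)oxindoles and 3-alkylideneindolines, and a free N–H is tolerated in the related Heck cyclisation of N-allyl-2-iodoanilines to 3-methylindoles. The pyrrole half of ring A closes 5-exo-dig, since a 6-endo closure would need a syn addition that the three-atom tether cannot reach. No stereocentre is created: the alkene of 10 carries two identical groups so its geometry has no meaning, the racemic C2 centre is destroyed, and the methine carbon of 11 bears two identical indolyl groups. The selectivity needed is cyclisation before transmetalation (no direct biaryl coupling at the iodide), which is secured because the tether holds the alkyne next to palladium and makes carbopalladation unimolecular, while the excess of 9 offsets protodeboronation.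

Step 5
Reactants: 11 ethyl 3-{bis[1-(tert-butoxycarbonyl)-1H-indol-3-yl]methyl}-1H-indole-2-carboxylate
Product: 12 ethyl 3-[di(1H-indol-3-yl)methyl]-1H-indole-2-carboxylate
Conditions: NaOEt (0.3 equiv), EtOH–THF (1:1), rt
Reagents that add atoms: none
Why: Alkoxide-catalysed alcoholysis of an N-acylindole-type carbamate, in which indolide is a good leaving group so ethoxide takes the Boc carbonyl under mild conditions, ethanol matches the ester so transesterification is degenerate, and acid, which could fragment a triindolylmethane by retro-Friedel–Crafts cleavage, is avoided.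

Step 6
Reactants: 12 ethyl 3-[di(1H-indol-3-yl)methyl]-1H-indole-2-carboxylate
Product: 13 {3-[di(1H-indol-3-yl)methyl]-1H-indol-2-yl}methanol
Conditions: LiAlH4 (5 equiv), THF, 0 °C to rt; then H2O, 15% aq NaOH, H2O
Reagents that add atoms: none
Why: Hydride reduction of an ester, in which excess LiAlH4 first deprotonates the three N–H groups and then reduces the 2-carboxylate to the primary alcohol as is standard for indole-2-carboxylates, and the basic work-up spares the acid-labile 2-(hydroxymethyl)indole.

Step 7
Reactants: 13 {3-[di(1H-indol-3-yl)methyl]-1H-indol-2-yl}methanol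
Product: 14 trisindolal, 3-[di(1H-indol-3-yl)methyl]-1H-indole-2-carbaldehyde
Conditions: activated MnO2 (10–15 equiv), THF–CH2Cl2, rt
Reagents that add atoms: none
Why: Selective MnO2 oxidation of a heterobenzylic alcohol, which proceeds under neutral anhydrous conditions on indol-2-ylmethanols and stops at the aldehyde because no hydrate can form.

## Compound list

1 | tert-butyl 3-iodo-1H-indole-1-carboxylate | CC(C)(C)OC(=O)n1cc(I)c2ccccc12 | starting material
2 | ethynyltrimethylsilane | C#C[Si](C)(C)C | starting material
3 | tert-butyl 3-[(trimethylsilyl)ethynyl]-1H-indole-1-carboxylate | CC(C)(C)OC(=O)n1cc(C#C[Si](C)(C)C)c2ccccc12 | intermediate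
4 | tert-butyl 3-ethynyl-1H-indole-1-carboxylate | CC(C)(C)OC(=O)n1cc(C#C)c2ccccc12 | intermediate
5 | 2-iodoaniline | Nc1ccccc1I | starting material
6 | ethyl glyoxylate | CCOC(=O)C=O | starting material
7 | ethyl (E)-2-[(2-iodophenyl)imino]acetate (not isolated) | CCOC(=O)/C=N/c1ccccc1I | intermediate
8 | ethyl 2-[(2-iodophenyl)amino]-4-[1-(tert-butoxycarbonyl)-1H-indol-3-yl]but-3-ynoate, racemic | CCOC(=O)C(Nc1ccccc1I)C#Cc1cn(C(=O)OC(C)(C)C)c2ccccc12 | intermediate
9 | tert-butyl 3-(4,4,5,5-tetramethyl-1,3,2-dioxaborolan-2-yl)-1H-indole-1-carboxylate | CC(C)(C)OC(=O)n1cc(B2OC(C)(C)C(C)(C)O2)c2ccccc12 | starting material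
10 | ethyl 3-{bis[1-(tert-butoxycarbonyl)-1H-indol-3-yl]methylidene}-2,3-dihydro-1H-indole-2-carboxylate, racemic (not isolated) | CCOC(=O)C1Nc2ccccc2C1=C(c1cn(C(=O)OC(C)(C)C)c2ccccc12)c1cn(C(=O)OC(C)(C)C)c2ccccc12 | intermediate
11 | ethyl 3-{bis[1-(tert-butoxycarbonyl)-1H-indol-3-yl]methyl}-1H-indole-2-carboxylate | CCOC(=O)c1[nH]c2ccccc2c1C(c1cn(C(=O)OC(C)(C)C)c2ccccc12)c1cn(C(=O)OC(C)(C)C)c2ccccc12 | intermediate
12 | ethyl 3-[di(1H-indol-3-yl)methyl]-1H-indole-2-carboxylate | CCOC(=O)c1[nH]c2ccccc2c1C(c1c[nH]c2ccccc12)c1c[nH]c2ccccc12 | intermediate
13 | {3-[di(1H-indol-3-yl)methyl]-1H-indol-2-yl}methanol | OCc1[nH]c2ccccc2c1C(c1c[nH]c2ccccc12)c1c[nH]c2ccccc12 | intermediate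
14 | trisindolal, 3-[di(1H-indol-3-yl)methyl]-1H-indole-2-carbaldehyde | O=Cc1[nH]c2ccccc2c1C(c1c[nH]c2ccccc12)c1c[nH]c2ccccc12 | target

## Step count and risks

Total step count: 7. Longest linear sequence: 7 steps (1 → 3 → 4 → 8 → 11 → 12 → 13 → 14).

**Steps most likely to fail**

**Step 4.**
- What may go wrong:
  - Base-triggered propargyl-to-allenyl isomerisation of the precursor may occur before oxidative addition.
  - Protodeboronation of the heteroaryl boronate may starve the congested vinylpalladium of its partner, which could then undergo 1,4-palladium migration to C4 of ring A or be reduced.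
  - Partial loss of Boc may occur under hot aqueous base.
- Fallback: it sets out from 5, returns at 12, and builds the methine by electrophilic substitution instead of by palladium.
  - 2-Iodoaniline 5 is annulated with ethyl pyruvate (CCOC(=O)C(C)=O; Pd(OAc)2, DABCO, DMF, 105 °C; enamine formation followed by intramolecular Heck reaction) to ethyl 1H-indole-2-carboxylate F1.
  - Vilsmeier–Haack formylation (POCl3, DMF) gives ethyl 3-formyl-1H-indole-2-carboxylate F2.
  - Acid-catalysed double Friedel–Crafts condensation of F2 with two equivalents of indole (c1ccc2[nH]ccc2c1; cat. p-TsOH, MeCN, rt) gives 12.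

**Step 3.**
- What may go wrong:
  - Acetylide transfer to an imine derived from a very weakly basic aniline may be sluggish.
  - Povarov-type cycloaddition or hydroarylation toward a quinoline may compete at the free ortho position.
  - Glaser homocoupling of the alkyne may occur if air enters.
- Fallback: it sets out from 4, returns at 8, and forms the C2–N bond by substitution instead of forming the C2–alkyne bond on an imine.
  - Alkyne 4 is deprotonated with LiN(SiMe3)2 (THF, −78 °C) and added to ethyl glyoxylate 6 to give racemic ethyl 2-hydroxy-4-[1-(tert-butoxycarbonyl)-1H-indol-3-yl]but-3-ynoate F3.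
  - MsCl/Et3N (CH2Cl2, −20 °C) converts it into ethyl 2-(methylsulfonyloxy)-4-[1-(tert-butoxycarbonyl)-1H-indol-3-yl]but-3-ynoate F4.
  - SN2 displacement at this doubly activated carbon with 2-iodoaniline 5 (2,6-lutidine, MeCN, rt to 40 °C) gives 8.

**Step 7.**
- What may go wrong:
  - Hydrogen abstraction at the methine C–H, which is activated by three indole rings, may lead to overoxidation to coloured methylium-type material.
  - The polar tris-N–H product may adsorb irreversibly on the oxidant.
- Fallback: it sets out from 12, returns at 14, and reaches the aldehyde oxidation level by reduction only, so that no oxidant meets the methine.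
  - Ester 12 is treated with MeNH(OMe)·HCl and excess iPrMgCl (THF, −10 °C) to give 3-[di(1H-indol-3-yl)methyl]-N-methoxy-N-methyl-1H-indole-2-carboxamide F5.
  - Reduction with LiAlH4 (THF, −20 to 0 °C) stops at the chelated tetrahedral intermediate, which releases 14 on aqueous work-up.

## Further compounds

F1 | step 4 | ethyl 1H-indole-2-carboxylate | CCOC(=O)c1cc2ccccc2[nH]1
F2 | step 4 | ethyl 3-formyl-1H-indole-2-carboxylate | CCOC(=O)c1[nH]c2ccccc2c1C=O
F3 | step 3 | ethyl 2-hydroxy-4-[1-(tert-butoxycarbonyl)-1H-indol-3-yl]but-3-ynoate, racemic | CCOC(=O)C(O)C#Cc1cn(C(=O)OC(C)(C)C)c2ccccc12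
F4 | step 3 | ethyl 2-(methylsulfonyloxy)-4-[1-(tert-butoxycarbonyl)-1H-indol-3-yl]but-3-ynoate, racemic | CCOC(=O)C(OS(C)(=O)=O)C#Cc1cn(C(=O)OC(C)(C)C)c2ccccc12
F5 | step 7 | 3-[di(1H-indol-3-yl)methyl]-N-methoxy-N-methyl-1H-indole-2-carboxamide | CON(C)C(=O)c1[nH]c2ccccc2c1C(c1c[nH]c2ccccc12)c1c[nH]c2ccccc12
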